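The plan rests on the one C=C bond that carries no hydrogen: C1=C2 of the 2,6,6-trimethylcyclohexene ring, flanked by the quaternary C6. Both olefinic carbons are traced back to ketone carbonyls, so the ring is opened to an acyclic 1,6-diketone. An intramolecular McMurry coupling unites these two electrophilic carbons by ketyl–ketyl union and deoxygenation. In one operation it closes the carbocycle and fixes the tetrasubstituted alkene without positional isomers. Its precursor is a 6,6,10-trimethyltrideca-10,12-diene-2,7-dione that already carries the finished (R)-chroman. The chroman is made by asymmetric allylic etherification and joined through a Heck reaction with a (Z)-iodoalkene.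

Key step: step 13

Assumption: the sense of induction in step 6 is assigned by analogy. The (S,S)-ligand is taken to give the (R)-chroman from the (Z)-carbonate. If the sense is opposite, the (R,R)-ligand is used and nothing else changes.

Step 1
Reactants: 1 2,5-dihydroxybenzaldehyde
Product: 2 2-hydroxy-5-(triisopropylsilyloxy)benzaldehyde
Conditions: TIPSCl, imidazole, CH2Cl2, 0 °C → rt
Reagents that add atoms: triisopropylsilyl chloride CC(C)[Si](Cl)(C(C)C)C(C)C
Why: The 2-OH is hydrogen-bonded to and flanked by the formyl group, so this standard O-silylation should take place at the free 5-OH only.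

Step 2
Reactants: 2 2-hydroxy-5-(triisopropylsilyloxy)benzaldehyde
Product: 3 2-ethenyl-4-(triisopropylsilyloxy)phenol
Conditions: Ph3PCH3Br, KOtBu (2.2 equiv each), THF, 0 °C → rt; product used without storage
Reagents that add atoms: methyltriphenylphosphonium bromide C[P+](c1ccccc1)(c1ccccc1)c1ccccc1.[Br-]
Why: In this Wittig methylenation the first equivalent of ylide only deprotonates the phenol and the second converts the aldehyde, as is usual for salicylaldehydes.

Step 3
Reactants: 4 but-2-yn-1-ol
Product: 6 (Z)-3-iodobut-2-en-1-ol, via cyclic alkenylaluminate 5 (not isolated)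
Conditions: Red-Al, THF, 0 °C → rt; then I2, −78 °C → rt
Reagents that add atoms: iodine II
Why: Hydroxyl-directed trans-hydroalumination of the propargylic alcohol places aluminium at C3 cis to the CH2O group in 5, and iodinolysis with retention gives the Z iodide.

Step 4
Reactants: 3 2-ethenyl-4-(triisopropylsilyloxy)phenol; 6 (Z)-3-iodobut-2-en-1-ol
Product: 8 2-[(3Z)-5-hydroxy-3-methylpent-3-en-1-yl]-4-(triisopropylsilyloxy)phenol, via bis(boryl) adduct 7 (not isolated)
Conditions: 9-BBN (2.2 equiv), THF, rt; then 6, PdCl2(dppf) (5 mol %), aq K3PO4, DMF, rt → 50 °C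
Reagents that add atoms: none
Why: 9-BBN adds to the styrene terminus (and masks the phenol as its borinate), and the B-alkyl Suzuki–Miyaura coupling proceeds with retention at the alkenyl iodide, so the Z geometry of 6 is carried into 8.

Step 5
Reactants: 8 2-[(3Z)-5-hydroxy-3-methylpent-3-en-1-yl]-4-(triisopropylsilyloxy)phenol
Product: 9 (2Z)-5-[2-hydroxy-5-(triisopropylsilyloxy)phenyl]-3-methylpent-2-en-1-yl methyl carbonate
Conditions: ClCO2Me (1.05 equiv), pyridine, CH2Cl2, −20 → 0 °C
Reagents that add atoms: methyl chloroformate COC(=O)Cl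
Why: Pyridine forms no phenoxide, so the primary allylic alcohol should be acylated faster than the ortho-substituted phenol in this chemoselective chloroformate acylation.

Step 6
Reactants: 9 (2Z)-5-[2-hydroxy-5-(triisopropylsilyloxy)phenyl]-3-methylpent-2-en-1-yl methyl carbonate
Product: 10 (2R)-2-ethenyl-2-methyl-6-(triisopropylsilyloxy)-3,4-dihydro-2H-chromene
Conditions: Pd2(dba)3·CHCl3 (2 mol %), (S,S)-DACH-phenyl bisphosphine ligand (6 mol %), AcOH (1 equiv), CH2Cl2, rt
Reagents that add atoms: none
Why: In this Tsuji–Trost asymmetric allylic alkylation with a phenol O-nucleophile, ionisation gives a π-allylpalladium complex that the phenol attacks at the more substituted terminus in a 6-exo closure, and the chiral pocket of the ligand (Curtin–Hammett regime, promoted by AcOH) sets C2 as R.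

Step 7
Reactants: 11 isobutyronitrile; 12 2-(3-chloropropyl)-2-methyl-1,3-dioxolane
Product: 13 2,2-dimethyl-5-(2-methyl-1,3-dioxolan-2-yl)pentanenitrile
Conditions: LDA, THF, −78 °C; then 12, DMPU, −78 → 45 °C
Reagents that add atoms: none
Why: SN2 alkylation of the small, strongly nucleophilic lithiated nitrile builds the quaternary carbon, and the ketal is inert to base.

Step 8
Reactants: 13 2,2-dimethyl-5-(2-methyl-1,3-dioxolan-2-yl)pentanenitrile
Product: 15 3,3-dimethyl-6-(2-methyl-1,3-dioxolan-2-yl)hexan-2-one, via N-H ketimine 14 (not isolated)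
Conditions: MeLi, Et2O, 0 °C → rt; then AcOH–NaOAc buffer (pH 5), THF–H2O, rt
Reagents that add atoms: methyllithium [Li]C; water O
Why: Organolithium addition to a non-enolisable nitrile stops at the metallated ketimine, and buffered hydrolysis of 14 should give the methyl ketone while sparing the dioxolane.

Step 9
Reactants: 16 prop-2-yn-1-ol
Product: 18 (Z)-3-iodo-2-methylprop-2-en-1-ol, via alkenylmagnesium chelate 17 (not isolated)
Conditions: MeMgBr (2.5 equiv), CuI (10 mol %), THF, −10 °C → rt; then I2, −30 °C → rt
Reagents that add atoms: methylmagnesium bromide C[Mg]Br; iodine II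
Why: Copper-catalysed, alkoxide-directed anti-carbomagnesiation delivers methyl to C2 and magnesium to C3 inside chelate 17, and iodinolysis with retention leaves iodine cis to CH2OH.

Step 10
Reactants: 18 (Z)-3-iodo-2-methylprop-2-en-1-ol
Product: 19 (Z)-3-bromo-1-iodo-2-methylprop-1-ene
Conditions: CBr4, PPh3, CH2Cl2, 0 °C
Reagents that add atoms: carbon tetrabromide BrC(Br)(Br)Br
Why: Appel bromination of a primary allylic alcohol under neutral conditions proceeds by SN2 without allylic shift or change of alkene geometry.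

Step 11
Reactants: 15 3,3-dimethyl-6-(2-methyl-1,3-dioxolan-2-yl)hexan-2-one; 19 (Z)-3-bromo-1-iodo-2-methylprop-1-ene
Product: 21 (Z)-11-iodo-6,6,10-trimethylundec-10-ene-2,7-dione, via iodoalkenyl keto ketal 20 (not isolated)
Conditions: LDA, THF, −78 °C; 19, −78 → −20 °C; then 1 M HCl, THF, rt
Reagents that add atoms: water O
Why: Ketone 15 can enolise only at its methyl group, so LDA gives a single enolate whose SN2 alkylation by the allylic bromide installs the CH2CH2 link with the Z iodoalkene untouched, and dilute acid then hydrolyses the dioxolane of 20.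

Step 12
Reactants: 10 (2R)-2-ethenyl-2-methyl-6-(triisopropylsilyloxy)-3,4-dihydro-2H-chromene; 21 (Z)-11-iodo-6,6,10-trimethylundec-10-ene-2,7-dione
Product: 22 (10Z,12E)-6,6,10-trimethyl-13-[(2R)-2-methyl-6-(triisopropylsilyloxy)-3,4-dihydro-2H-chromen-2-yl]trideca-10,12-diene-2,7-dione
Conditions: Pd(OAc)2 (10 mol %), Ag2CO3, MeCN, 40 °C, dark
Reagents that add atoms: none
Why: In this silver-modified, ligand-free Heck reaction the alkenylpalladium adds to the free CH2 terminus of the vinyl group, the quaternary C2 leaves a single β-hydrogen for syn elimination so the new alkene is E, and the Z geometry of the iodide is retained.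

Step 13
Reactants: 22 (10Z,12E)-6,6,10-trimethyl-13-[(2R)-2-methyl-6-(triisopropylsilyloxy)-3,4-dihydro-2H-chromen-2-yl]trideca-10,12-diene-2,7-dione
Product: 24 (2R)-2-methyl-2-[(1E,3Z)-4-methyl-6-(2,6,6-trimethylcyclohex-1-en-1-yl)hexa-1,3-dien-1-yl]-6-(triisopropylsilyloxy)-3,4-dihydro-2H-chromene, via titanium pinacolate 23 (not isolated)
Conditions: TiCl3(DME)1.5, Zn–Cu, DME, reflux; 22 added by syringe pump at high dilution, then reflux; aq K2CO3 work-up
Reagents that add atoms: none
Why: Low-valent titanium transfers one electron to each ketone of 22, the two ketyl carbons (C2 and C7 of the chain, both electrophilic before reduction) combine to the titanium pinacolate 23, and at reflux the oxophilic metal removes both oxygens to leave the C=C bond. The closest known reaction type is the intramolecular McMurry coupling of 1,6-diketones to 1,2-dialkylcyclohexenes, a reaction that also tolerates polyenes, as in the coupling of polyenals to carotenoids. The ring closes as a six-membered carbocycle by direct C2–C7 union (chain C7, C2, C3, C4, C5, C6 become ring C1 to C6), helped by the gem-dimethyl group and kept intramolecular by slow addition at high dilution. No lasting stereocentre is formed: the two carbinol centres of 23 are erased on deoxygenation, and C2 of the chroman is remote and not involved. The step needs positional selectivity, which is built in because the alkene can only appear where the two carbonyl groups stood (no exocyclic or trisubstituted isomers as in cationic closures), and chemoselectivity, which rests on only the two C=O groups being able to bind titanium and accept its electrons, whereas the diene, the aryl silyl ether and the ring ether offer no carbonyl or free hydroxyl group. Aldol side reactions are disfavoured because they would need attack on the neopentyl-type C7 carbonyl or closure of a seven-membered ring.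

Step 14
Reactants: 24 (2R)-2-methyl-2-[(1E,3Z)-4-methyl-6-(2,6,6-trimethylcyclohex-1-en-1-yl)hexa-1,3-dien-1-yl]-6-(triisopropylsilyloxy)-3,4-dihydro-2H-chromene
Product: 25 (2R)-2-methyl-2-[(1E,3Z)-4-methyl-6-(2,6,6-trimethylcyclohex-1-en-1-yl)hexa-1,3-dien-1-yl]-3,4-dihydro-2H-chromen-6-ol
Conditions: TBAF, AcOH, THF, 0 °C
Reagents that add atoms: none
Why: Fluoride cleaves the aryl silyl ether (Si–F bond strength) and the acetic acid buffer protonates the phenoxide at once, so the diene, the tertiary allylic ether and C2 stay untouched.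

Compound list
1 | 2,5-dihydroxybenzaldehyde | O=Cc1cc(O)ccc1O | starting material
2 | 2-hydroxy-5-(triisopropylsilyloxy)benzaldehyde | O=Cc1cc(O[Si](C(C)C)(C(C)C)C(C)C)ccc1O | intermediate
3 | 2-ethenyl-4-(triisopropylsilyloxy)phenol | C=Cc1cc(O[Si](C(C)C)(C(C)C)C(C)C)ccc1O | intermediate
4 | but-2-yn-1-ol | CC#CCO | starting material
5 | cyclic alkenylaluminate (sodium 2,2-bis(2-methoxyethoxy)-3-methyl-1-oxa-2-aluminacyclopent-3-en-2-uide) | CC1=CCO[Al-]1(OCCOC)OCCOC.[Na+] | intermediate
6 | (Z)-3-iodobut-2-en-1-ol | C/C(I)=C/CO | intermediate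
7 | bis(boryl) adduct (aryl O-borinate and B-alkyl-9-BBN from 3) | CC(C)[Si](Oc1ccc(OB2C3CCCC2CCC3)c(CCB2C3CCCC2CCC3)c1)(C(C)C)C(C)C | intermediate
8 | 2-[(3Z)-5-hydroxy-3-methylpent-3-en-1-yl]-4-(triisopropylsilyloxy)phenol | C/C(CCc1cc(O[Si](C(C)C)(C(C)C)C(C)C)ccc1O)=C/CO | intermediate
9 | (2Z)-5-[2-hydroxy-5-(triisopropylsilyloxy)phenyl]-3-methylpent-2-en-1-yl methyl carbonate | C/C(CCc1cc(O[Si](C(C)C)(C(C)C)C(C)C)ccc1O)=C/COC(=O)OC | intermediate
10 | (2R)-2-ethenyl-2-methyl-6-(triisopropylsilyloxy)-3,4-dihydro-2H-chromene | C=C[C@@]1(C)CCc2cc(O[Si](C(C)C)(C(C)C)C(C)C)ccc2O1 | intermediate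
11 | isobutyronitrile | CC(C)C#N | starting material
12 | 2-(3-chloropropyl)-2-methyl-1,3-dioxolane | CC1(CCCCl)OCCO1 | starting material
13 | 2,2-dimethyl-5-(2-methyl-1,3-dioxolan-2-yl)pentanenitrile | CC1(CCCC(C)(C)C#N)OCCO1 | intermediate
14 | N-H ketimine, 3,3-dimethyl-6-(2-methyl-1,3-dioxolan-2-yl)hexan-2-imine | CC(=N)C(C)(C)CCCC1(C)OCCO1 | intermediate
15 | 3,3-dimethyl-6-(2-methyl-1,3-dioxolan-2-yl)hexan-2-one | CC(=O)C(C)(C)CCCC1(C)OCCO1 | intermediate
16 | prop-2-yn-1-ol | C#CCO | starting material
17 | alkenylmagnesium chelate (4-methyl-1-oxa-2-magnesacyclopent-3-ene) | CC1=C[Mg]OC1 | intermediate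
18 | (Z)-3-iodo-2-methylprop-2-en-1-ol | OC/C(C)=C\I | intermediate
19 | (Z)-3-bromo-1-iodo-2-methylprop-1-ene | BrC/C(C)=C\I | intermediate
20 | (Z)-1-iodo-2,6,6-trimethyl-9-(2-methyl-1,3-dioxolan-2-yl)non-1-en-5-one | CC1(CCCC(C)(C)C(=O)CC/C(C)=C\I)OCCO1 | intermediate
21 | (Z)-11-iodo-6,6,10-trimethylundec-10-ene-2,7-dione | CC(=O)CCCC(C)(C)C(=O)CC/C(C)=C\I | intermediate
22 | (10Z,12E)-6,6,10-trimethyl-13-[(2R)-2-methyl-6-(triisopropylsilyloxy)-3,4-dihydro-2H-chromen-2-yl]trideca-10,12-diene-2,7-dione | CC(=O)CCCC(C)(C)C(=O)CC/C(C)=C\C=C\[C@@]1(C)CCc2cc(O[Si](C(C)C)(C(C)C)C(C)C)ccc2O1 | intermediate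
23 | titanium pinacolate (formal 2-titana-1,3-dioxolane fused to the new ring; the two carbinol centres are transient and left open) | CC12CCCC(C)(C)C1(CC/C(C)=C\C=C\[C@@]1(C)CCc3cc(O[Si](C(C)C)(C(C)C)C(C)C)ccc3O1)O[Ti]O2 | intermediate
24 | (2R)-2-methyl-2-[(1E,3Z)-4-methyl-6-(2,6,6-trimethylcyclohex-1-en-1-yl)hexa-1,3-dien-1-yl]-6-(triisopropylsilyloxy)-3,4-dihydro-2H-chromene | CC1=C(CC/C(C)=C\C=C\[C@@]2(C)CCc3cc(O[Si](C(C)C)(C(C)C)C(C)C)ccc3O2)C(C)(C)CCC1 | intermediate
25 | (2R)-2-methyl-2-[(1E,3Z)-4-methyl-6-(2,6,6-trimethylcyclohex-1-en-1-yl)hexa-1,3-dien-1-yl]-3,4-dihydro-2H-chromen-6-ol | CC1=C(CC/C(C)=C\C=C\[C@@]2(C)CCc3cc(O)ccc3O2)C(C)(C)CCC1 | target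

Total step count: 14. Longest linear sequence: 8 steps (1, 2, 4, 5, 6, 12, 13, 14).

Steps most likely to fail

Step 13. Deoxygenation of the hindered, fully substituted pinacolate needs reflux. At that temperature, electron transfer or Lewis-acid assistance by titanium and zinc salts may cleave the tertiary, doubly allylic C2–O bond of the chroman. The 10Z alkene may also isomerise, or the reaction may stall at the diol stage. The fallback separates C–C bond formation from deoxygenation and sets out from 22. SmI2 in THF/t-BuOH at low temperature closes the same C2–C7 bond by ketyl–ketyl pinacol coupling to the cis-cyclohexane-1,2-diol F1. It is drawn as one of the two cis diastereomers, and both converge later. Thiocarbonyldiimidazole in warm toluene gives the cyclic thionocarbonate F2. Corey–Winter elimination in its mild variant (1,3-dimethyl-2-phenyl-1,3,2-diazaphospholidine, 40 °C) gives the tetrasubstituted alkene and returns to the route at 24.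

Step 12. Insertion into the alkene next to the quaternary carbon may be slow. This gives Pd(0) time to ionise the allylic aryl ether (erosion of configuration at C2, ring opening) and gives the alkenylpalladium time to lose its Z geometry. The fallback is palladium-free and sets out from 10. Lemieux–Johnson cleavage (OsO4 cat., NaIO4, 2,6-lutidine) gives the chroman-2-carbaldehyde F3. Chromium(II)-mediated Takai-type olefination with Bu3SnCHBr2 (CrCl2, LiI, THF–DMF) gives the (E)-alkenylstannane F4. Copper(I) thiophene-2-carboxylate in NMP at 0 °C → rt couples F4 with iodide 21, with retention at both partners, and returns to the route at 22.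

Step 6. Facial discrimination between the equilibrating π-allylpalladium complexes may be incomplete, or intermolecular etherification may compete with ring closure. In the fallback the stereocentre is set by reagent-controlled epoxidation and a stereospecific opening, and the sequence sets out from 8. Sharpless epoxidation with stoichiometric Ti(OiPr)4, D-(−)-diethyl tartrate and TBHP gives the (2R,3S)-epoxy alcohol F5. Camphorsulfonic acid (cat.) triggers 6-exo opening by the phenol at the tertiary carbon with inversion to the chromanyl diol F6. Thiocarbonyldiimidazole gives the thionocarbonate F7. Corey–Winter elimination with the same diazaphospholidine releases the vinyl group and returns to the route at 10.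

Further compounds
F1 | step 13 | cis-1-methyl-3,3-dimethyl-2-{(3Z,5E)-3-methyl-6-[(2R)-2-methyl-6-(triisopropylsilyloxy)-3,4-dihydro-2H-chromen-2-yl]hexa-3,5-dien-1-yl}cyclohexane-1,2-diol (one cis diastereomer drawn) | C[C@]1(O)CCCC(C)(C)[C@]1(O)CC/C(C)=C\C=C\[C@@]2(C)CCc3cc(O[Si](C(C)C)(C(C)C)C(C)C)ccc3O2
F2 | step 13 | cyclic thionocarbonate of F1 | C[C@]12CCCC(C)(C)[C@@]1(CC/C(C)=C\C=C\[C@@]1(C)CCc3cc(O[Si](C(C)C)(C(C)C)C(C)C)ccc3O1)OC(=S)O2
F3 | step 12 | (2R)-2-methyl-6-(triisopropylsilyloxy)-3,4-dihydro-2H-chromene-2-carbaldehyde | O=C[C@@]1(C)CCc2cc(O[Si](C(C)C)(C(C)C)C(C)C)ccc2O1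
F4 | step 12 | (2R)-2-methyl-2-[(E)-2-(tributylstannyl)ethenyl]-6-(triisopropylsilyloxy)-3,4-dihydro-2H-chromene | CCCC[Sn](CCCC)(CCCC)/C=C/[C@@]1(C)CCc2cc(O[Si](C(C)C)(C(C)C)C(C)C)ccc2O1
F5 | step 6 | [(2R,3S)-3-{2-[2-hydroxy-5-(triisopropylsilyloxy)phenyl]ethyl}-3-methyloxiran-2-yl]methanol | C[C@@]1(CCc2cc(O[Si](C(C)C)(C(C)C)C(C)C)ccc2O)O[C@@H]1CO
F6 | step 6 | (1R)-1-[(2R)-2-methyl-6-(triisopropylsilyloxy)-3,4-dihydro-2H-chromen-2-yl]ethane-1,2-diol | OC[C@@H](O)[C@@]1(C)CCc2cc(O[Si](C(C)C)(C(C)C)C(C)C)ccc2O1
F7 | step 6 | (4R)-4-[(2R)-2-methyl-6-(triisopropylsilyloxy)-3,4-dihydro-2H-chromen-2-yl]-1,3-dioxolane-2-thione | S=C1OC[C@@H](O1)[C@@]1(C)CCc2cc(O[Si](C(C)C)(C(C)C)C(C)C)ccc2O1
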